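Slowness was what I looked at first: the feed of J lasts 40 s, yet in birch, with J at 0% by 1.33 h, Q was still falling hours later. So I kept books on J, the limiting reagent.

the same everywhere: J 20 mM (fed, over 40 s)

|  | X | remark | time |
|---|---|---|---|
| birch | 48 µM | run made earlier |  |
| elm | 110 µM | run made earlier |  |
| flask | 72 µM |  | 4.0 h |

| run | time / h | Q / % | J / % |
|---|---|---|---|
| birch | 0.133 | 46 | 48 |
| birch | 0.200 | 65 | 29 |
| birch | 0.417 | 92 | 7 |
| birch | 0.667 | 95 | 3 |
| birch | 1.33 | 98 | 0 |
| birch | 2.00 | 95 | 0 |
| birch | 4.00 | 92 | 0 |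
| elm | 0.133 | 74 | 18 |
| elm | 0.200 | 85 | 11 |
| elm | 0.417 | 84 | 0 |
| elm | 0.667 | 80 | 0 |
| elm | 1.33 | 60 | 2 |
| elm | 2.00 | 59 | 0 |
| elm | 4.00 | 48 | 0 |

(scatter of a reading: 2 percentage points)



- time up to 4.0 h at which Q stands highest
- the amount of Q, in percent of the J charged, at that time

In birch, Q read 98% at 1.33 h and 92% at 4.00 h, so 6 percentage points left the books. In elm, with J at 0%, Q went from 84% at 0.417 h to 48% at 4.00 h, so 36 points left.

I replaced each fall by one mean rate d, the logarithm of first over last Q divided by the time between. That gave 0.0237 h⁻¹ for birch and 0.156 h⁻¹ for elm. From birch to elm, d rose 6.58 times while cX rose 2.29 times.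

A straight line through the two reaches zero at cX = 36.9 µM. Per charged J, this is the loss-free ratio, the X per J at which the line gives no mean loss: 0.00185. It is a reading from two runs, with their scatter. The flask stands above it, at 0.00360, so I reckoned d = 0.0750 h⁻¹ for the flask.

The forecast gave 93% at 0.5 h, on the ground that “The maximum falls where J's remaining rate matches the loss”.

The flask gave 93.4% at 0.478 h.

    J + X → Z + Q (k = 0.390 M⁻¹ s⁻¹)
    J + Z → Q + Z, rate k2*[Z]*[J] (k = 44.0 M⁻¹ s⁻¹)
    Q + X ⇌ G + X, rate k3*[X]*[Q] forward; the back reaction follows from the equilibrium constant (K = 1.30, k = 12.0 M⁻¹ s⁻¹)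

The forecast held, and the drawn-out feed made no difference to the peak: it lasted 40 s against 0.478 h. Carrying my mean rate from that peak to 4.0 h gives 71.8% of Q, and the flask held 70.4% beside 29.6% of G, so the mean erred by 1.4 points. The neighbouring flask, the same recipe with 80 mM of J, had 9.00 × 10⁻⁴ X per J, less than the loss-free ratio, so the line gives no mean loss there. At 4.00 h, the neighbouring flask held 0.202% of G and 99.8% of Q.

The numbers in the tables are simulated with constants of no real substance; noise was put on by code.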